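The target, an achiral ester of two furan-terminated diynyl chains, is cut at the C7–C8 bond of its O-henicosadiynyl chain: a CH2–CH2 bond inside the (CH2)13 tether that separates the ester oxygen from the C14–C17 diyne, far from both furan rings. Each of these carbons is read as the α-carbon of a carboxylic acid, so the bond is formed by a nickel-electrocatalytic doubly decarboxylative coupling of two N-hydroxyphthalimide esters: the 8-acyloxyoctanoate 11, which already holds the whole acyl part, and the furyl-pentadecadiynoate 18. One cathodic operation expels two CO2 and joins two primary radicals; this reductive Kolbe-type union spares the oxidation-labile furans.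

Key step: step 13

Remark: the target has no stereocentre and no stereogenic double bond, so the SMILES describes one achiral compound and no stereocontrol is needed.
Remark: furan, 1,11-dibromoundecane, 1,4-dibromobutane, hex-5-ynoic acid, non-8-ynoic acid and 8-hydroxyoctanoic acid are taken as commercially available.
Remark: 2-furyllithium 2 is made once as a titrated THF solution, kept cold under argon, and divided between the two alkylations (steps 2 and 8); it is not isolated as a solid.

Step 1
Reactants: 1 furan
Product: 2 2-furyllithium
Conditions: furan (slight excess), n-BuLi, THF, −20 to 0 °C; solution titrated, kept at −20 °C under Ar and used in two portions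
Reagents that add atoms: n-butyllithium, [Li]CCCC
Why: n-BuLi deprotonates furan selectively at C2 next to the ring oxygen (α-lithiation of furan), and the resulting THF solution of 2-furyllithium should be stable at or below 0 °C long enough to serve both alkylations.

Step 2
Reactants: 2 2-furyllithium; 3 1,11-dibromoundecane
Product: 4 2-(11-bromoundecyl)furan
Conditions: solution of 2 added by cannula to 3 (3 equiv), THF, −78 °C to rt
Reagents that add atoms: none
Why: 2-furyllithium displaces one bromide of the primary dibromide in an SN2 alkylation, the threefold excess of 3 and the inverse addition favouring mono-substitution (alkylation of an α-lithiofuran).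

Step 3
Reactants: 4 2-(11-bromoundecyl)furan
Product: 5 2-(tridec-12-yn-1-yl)furan
Conditions: lithium acetylide–ethylenediamine complex, DMSO, 10 °C to rt
Reagents that add atoms: lithium acetylide–ethylenediamine complex, [Li]C#C.NCCN
Why: SN2 alkylation of lithium acetylide by the unhindered primary bromide in DMSO should give the terminal alkyne, the 2-alkylfuran being inert to the base (acetylide alkylation).

Step 4
Reactants: 6 hex-5-ynoic acid
Product: 7 6-bromohex-5-ynoic acid
Conditions: NBS, AgNO3 (cat.), acetone, rt, dark
Reagents that add atoms: N-bromosuccinimide, O=C1CCC(=O)N1Br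
Why: silver-catalysed electrophilic bromination of the terminal alkyne C–H through the silver acetylide gives the 1-bromoalkyne and leaves the carboxylic acid untouched.

Step 5
Reactants: 5 2-(tridec-12-yn-1-yl)furan; 7 6-bromohex-5-ynoic acid
Product: 8 19-(furan-2-yl)nonadeca-5,7-diynoic acid
Conditions: CuCl (cat.), NH2OH·HCl, 70% aq. EtNH2, MeOH/THF, 0 °C to rt; cold aq. citric acid work-up
Reagents that add atoms: none
Why: Cadiot–Chodkiewicz coupling of the copper(I) acetylide of 5 with the 1-bromoalkyne 7 should give the unsymmetrical conjugated diyne, the acid travelling as its ethylammonium salt and being released by mild acidification that the furan tolerates.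

Step 6
Reactants: 9 8-hydroxyoctanoic acid
Product: 10 1,3-dioxoisoindolin-2-yl 8-hydroxyoctanoate
Conditions: N-hydroxyphthalimide, DIC, THF, 0 °C to rt (no DMAP)
Reagents that add atoms: N-hydroxyphthalimide, O=C1c2ccccc2C(=O)N1O
Why: in this carbodiimide active-ester formation the O-acylisourea should be intercepted much faster by the acidic α-effect nucleophile N-hydroxyphthalimide than by the unactivated primary hydroxyl when no acyl-transfer catalyst is present, so the free ω-hydroxy ester is expected without oligomerisation.

Step 7
Reactants: 8 19-(furan-2-yl)nonadeca-5,7-diynoic acid; 10 1,3-dioxoisoindolin-2-yl 8-hydroxyoctanoate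
Product: 11 1,3-dioxoisoindolin-2-yl 8-{[19-(furan-2-yl)nonadeca-5,7-diynoyl]oxy}octanoate
Conditions: DIC, DMAP (5 mol%), CH2Cl2, 0 °C
Reagents that add atoms: none
Why: Steglich esterification, in which the DIC/DMAP-activated acid 8 acylates the primary hydroxyl of 10 at 0 °C while the far less electrophilic N-acyloxyphthalimide is expected to survive the small DMAP charge.

Step 8
Reactants: 2 2-furyllithium; 12 1,4-dibromobutane
Product: 13 2-(4-bromobutyl)furan
Conditions: second portion of the solution of 2 added by cannula to 12 (3 equiv), THF, −78 °C to rt
Reagents that add atoms: none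
Why: the same SN2 mono-alkylation of 2-furyllithium as in step 2, with the excess dibromide suppressing double substitution.

Step 9
Reactants: 13 2-(4-bromobutyl)furan
Product: 14 2-(hex-5-yn-1-yl)furan
Conditions: lithium acetylide–ethylenediamine complex, DMSO, 10 °C to rt
Reagents that add atoms: lithium acetylide–ethylenediamine complex, [Li]C#C.NCCN
Why: SN2 alkylation of lithium acetylide by the primary bromide, as in step 3.

Step 10
Reactants: 15 non-8-ynoic acid
Product: 16 9-bromonon-8-ynoic acid
Conditions: NBS, AgNO3 (cat.), acetone, rt, dark
Reagents that add atoms: N-bromosuccinimide, O=C1CCC(=O)N1Br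
Why: silver-catalysed bromination of the terminal alkyne C–H, as in step 4.

Step 11
Reactants: 14 2-(hex-5-yn-1-yl)furan; 16 9-bromonon-8-ynoic acid
Product: 17 15-(furan-2-yl)pentadeca-8,10-diynoic acid
Conditions: CuCl (cat.), NH2OH·HCl, 70% aq. EtNH2, MeOH, 0 °C to rt; cold aq. citric acid work-up
Reagents that add atoms: none
Why: Cadiot–Chodkiewicz coupling of the copper acetylide of 14 with the bromoalkyne 16 should give the unsymmetrical diynoic acid, as in step 5.

Step 12
Reactants: 17 15-(furan-2-yl)pentadeca-8,10-diynoic acid
Product: 18 1,3-dioxoisoindolin-2-yl 15-(furan-2-yl)pentadeca-8,10-diynoate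
Conditions: N-hydroxyphthalimide, DIC, DMAP (10 mol%), CH2Cl2, rt
Reagents that add atoms: N-hydroxyphthalimide, O=C1c2ccccc2C(=O)N1O
Why: carbodiimide coupling with DMAP catalysis converts the acid into its redox-active N-acyloxyphthalimide ester.

Step 13
Reactants: 11 1,3-dioxoisoindolin-2-yl 8-{[19-(furan-2-yl)nonadeca-5,7-diynoyl]oxy}octanoate; 18 1,3-dioxoisoindolin-2-yl 15-(furan-2-yl)pentadeca-8,10-diynoate
Product: 19 21-(furan-2-yl)henicosa-14,16-diyn-1-yl 19-(furan-2-yl)nonadeca-5,7-diynoate
Conditions: 18 (3 equiv), NiCl2·6H2O (20 mol%), 2,2':6',2''-terpyridine (20 mol%), AgNO3 (0.3 equiv), NaI, DMF, Mg anode/RVC cathode, constant current, undivided cell, rt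
Reagents that add atoms: none
Why: Cathodic, terpyridine-nickel-mediated single-electron reduction of each N-acyloxyphthalimide gives a radical anion that fragments to phthalimide anion, CO2 and a primary alkyl radical; low-valent nickel captures the two radicals in turn and reductive elimination from the dialkylnickel species forms the CH2–CH2 bond (C7–C8 of the alkoxy chain), the magnesium anode supplying the electrons. The closest known reaction type is the nickel-electrocatalytic doubly decarboxylative C(sp3)–C(sp3) cross-coupling of two redox-active esters, established for primary/primary pairs and in effect a reductive counterpart of the mixed Kolbe electrolysis. No ring is closed and no stereocentre is created. The selectivity needed is crossed over homo-coupling; it is statistical and is secured by the threefold excess of the simpler ester 18 and by the expected easy chromatographic separation of the hydrocarbon-like 18/18 dimer and the diester 11/11 dimer from the monoester 19. Chemoselectivity rests on the substrate: both radicals are primary and at least five CH2 groups away from the nearest diyne carbon, so cyclisation should not compete with capture at nickel, and the reductive mode with a sacrificial anode keeps the anodically fragile 2-alkylfurans (which a classical oxidative Kolbe would destroy), the inner ester and the internal diynes out of the redox chemistry.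

Compound list
1 | furan | c1ccoc1 | starting material
2 | 2-furyllithium | [Li]c1ccco1 | intermediate
3 | 1,11-dibromoundecane | BrCCCCCCCCCCCBr | starting material
4 | 2-(11-bromoundecyl)furan | BrCCCCCCCCCCCc1ccco1 | intermediate
5 | 2-(tridec-12-yn-1-yl)furan | C#CCCCCCCCCCCCc1ccco1 | intermediate
6 | hex-5-ynoic acid | OC(=O)CCCC#C | starting material
7 | 6-bromohex-5-ynoic acid | OC(=O)CCCC#CBr | intermediate
8 | 19-(furan-2-yl)nonadeca-5,7-diynoic acid | OC(=O)CCCC#CC#CCCCCCCCCCCCc1ccco1 | intermediate
9 | 8-hydroxyoctanoic acid | OCCCCCCCC(=O)O | starting material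
10 | 1,3-dioxoisoindolin-2-yl 8-hydroxyoctanoate | OCCCCCCCC(=O)ON1C(=O)c2ccccc2C1=O | intermediate
11 | 1,3-dioxoisoindolin-2-yl 8-{[19-(furan-2-yl)nonadeca-5,7-diynoyl]oxy}octanoate | O=C(CCCC#CC#CCCCCCCCCCCCc1ccco1)OCCCCCCCC(=O)ON1C(=O)c2ccccc2C1=O | intermediate
12 | 1,4-dibromobutane | BrCCCCBr | starting material
13 | 2-(4-bromobutyl)furan | BrCCCCc1ccco1 | intermediate
14 | 2-(hex-5-yn-1-yl)furan | C#CCCCCc1ccco1 | intermediate
15 | non-8-ynoic acid | OC(=O)CCCCCCC#C | starting material
16 | 9-bromonon-8-ynoic acid | OC(=O)CCCCCCC#CBr | intermediate
17 | 15-(furan-2-yl)pentadeca-8,10-diynoic acid | OC(=O)CCCCCCC#CC#CCCCCc1ccco1 | intermediate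
18 | 1,3-dioxoisoindolin-2-yl 15-(furan-2-yl)pentadeca-8,10-diynoate | O=C(CCCCCCC#CC#CCCCCc1ccco1)ON1C(=O)c2ccccc2C1=O | intermediate
19 | 21-(furan-2-yl)henicosa-14,16-diyn-1-yl 19-(furan-2-yl)nonadeca-5,7-diynoate | O=C(CCCC#CC#CCCCCCCCCCCCc1ccco1)OCCCCCCCCCCCCCC#CC#CCCCCc1ccco1 | target

Total step count: 13.
Longest linear sequence: 6 steps (1, 2, 3, 5, 7, 13; the branch 1, 8, 9, 11, 12, 13 is equally long).

Steps most likely to fail

Step 13. Homo-dimerisation of each radical precursor may outrun the crossed coupling, and low-valent nickel may be sequestered by the conjugated diynes (oligomerisation), stalling turnover. The fallback is a copper-catalysed alkyl–alkyl Grignard cross-coupling, free of nickel and of radicals; it sets out from 8 and 14 and comes back to the route at 19. Acid 8 would be esterified with 7-bromoheptan-1-ol (OCCCCCCCBr; DIC, DMAP, CH2Cl2) to 7-bromoheptyl 19-(furan-2-yl)nonadeca-5,7-diynoate F1. Oct-7-yn-1-ol (OCCCCCCC#C) would be brominated (NBS, AgNO3, acetone) to 8-bromooct-7-yn-1-ol F2, and Cadiot–Chodkiewicz coupling of F2 with 14 should give 14-(furan-2-yl)tetradeca-7,9-diyn-1-ol F3. Appel bromination (CBr4, PPh3, CH2Cl2, 0 °C) would give 2-(14-bromotetradeca-5,7-diyn-1-yl)furan F4, and magnesium in THF would give [14-(furan-2-yl)tetradeca-7,9-diyn-1-yl]magnesium bromide F5. Slow addition of F5 to F1 with catalytic Li2CuCl4 in THF/NMP at −20 to 0 °C should form the same CH2–CH2 bond and give 19, substitution at the primary bromide being expected to outpace addition to the ester at this temperature.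

Step 7. DMAP-mediated acyl transfer from the N-acyloxyphthalimide of 10 to its own hydroxyl (oligoester formation) may compete with the wanted acylation by 8. The fallback installs the redox-active ester last behind a temporary allyl ester; it sets out from 8 and 9 and comes back at 11. Acid 9 would be alkylated with allyl bromide (KHCO3, DMF) to allyl 8-hydroxyoctanoate F6. Steglich esterification of F6 with 8 (DIC, DMAP, CH2Cl2) would give 8-(allyloxy)-8-oxooctyl 19-(furan-2-yl)nonadeca-5,7-diynoate F7. Deallylation with Pd(PPh3)4 and morpholine in THF at rt should release 8-{[19-(furan-2-yl)nonadeca-5,7-diynoyl]oxy}octanoic acid F8, which N-hydroxyphthalimide, DIC and catalytic DMAP would convert into 11.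

Step 5 (the same applies to step 11). Halogen–copper exchange and homocoupling of the bromoalkyne may erode the crossed diyne. The fallback is a Glaser–Hay oxidative hetero-coupling of the two terminal alkynes, which avoids the bromoalkyne; it sets out from 5 and 6 and comes back at 8. Alkyne 5 and a fivefold excess of the cheap acid 6 would be coupled with CuCl/TMEDA under O2 in acetone, so that 5 is channelled statistically into 8; the polar diacid homodimer of 6 should separate readily on silica. This fallback makes no new compound (F0).

Further compounds
F1 | step 13 | 7-bromoheptyl 19-(furan-2-yl)nonadeca-5,7-diynoate | O=C(CCCC#CC#CCCCCCCCCCCCc1ccco1)OCCCCCCCBr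
F2 | step 13 | 8-bromooct-7-yn-1-ol | OCCCCCCC#CBr
F3 | step 13 | 14-(furan-2-yl)tetradeca-7,9-diyn-1-ol | OCCCCCCC#CC#CCCCCc1ccco1
F4 | step 13 | 2-(14-bromotetradeca-5,7-diyn-1-yl)furan | BrCCCCCCC#CC#CCCCCc1ccco1
F5 | step 13 | [14-(furan-2-yl)tetradeca-7,9-diyn-1-yl]magnesium bromide | Br[Mg]CCCCCCC#CC#CCCCCc1ccco1
F6 | step 7 | allyl 8-hydroxyoctanoate | OCCCCCCCC(=O)OCC=C
F7 | step 7 | 8-(allyloxy)-8-oxooctyl 19-(furan-2-yl)nonadeca-5,7-diynoate | O=C(CCCC#CC#CCCCCCCCCCCCc1ccco1)OCCCCCCCC(=O)OCC=C
F8 | step 7 | 8-{[19-(furan-2-yl)nonadeca-5,7-diynoyl]oxy}octanoic acid | O=C(CCCC#CC#CCCCCCCCCCCCc1ccco1)OCCCCCCCC(=O)O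
F0 | step 5 | none | none
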